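The pitfall is to take equal charges and an equal 3.0 d as equal flasks. The set-ups differ in how long each charge works at full strength, measured against the time the chemistry needs.

| flask | substrate | reagent | initiator | remark | time |
|---|---|---|---|---|---|
| spring | 0.050 M | 0.050 M | 3.4 mM | run made earlier |  |
| summer | 0.050 M | 0.050 M | 5.1 mM | run made earlier |  |
| oak | 0.050 M | 0.0500 M | 3.4 mM | one stirred flow tank at steady state, fed with the mixture as stated, mean residence time 3.0 d |  |
| cedar | 0.050 M | 0.0500 M | 3.4 mM | everything together in a closed stirred flask, run for 3.0 d | 3.0 d |
| alder | 0.050 M (fed, over 1.50 d) | 0.0500 M | 3.4 mM | a stirred flask in which substrate is dosed at a steady rate over 1.50 d without added volume, worked up at 3.0 d | 3.0 d |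
| ash | 0.050 M | 0.0500 M (fed, over 1.50 d) | 3.4 mM | a stirred flask in which reagent is dosed at a steady rate over 1.50 d without added volume, worked up at 3.0 d | 3.0 d |

spring run (percent of the substrate charged)

| time / d | target / % | substrate / % |
|---|---|---|
| 0.208 | 9.3 | 90.6 |
| 0.625 | 22.7 | 77.3 |
| 1.04 | 30.9 | 67.5 |
| 1.67 | 39.6 | 57.2 |
| 2.50 | 47.1 | 48.3 |
| 3.00 | 51.0 | 44.1 |

summer run (percent of the substrate charged)

| time / h | target / % | substrate / % |
|---|---|---|
| 2.50 | 5.7 | 94.3 |
| 5.00 | 11.0 | 88.0 |
| 8.00 | 16.7 | 82.8 |
| 10.0 | 19.3 | 79.3 |
| 12.0 | 21.9 | 76.3 |
| 15.0 | 25.4 | 72.3 |

(readings scatter by 0.3 percentage points)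

- the stated concentrations are those of everything mixed, before any reaction; amounts are the same in each set-up
- the feed brings no volume worth counting
- the earlier runs were made in a closed, stirred flask

- the set-up with the highest amount of target at the outlet or at the end, in percent of the substrate put in ("none" if the first two lie within 2 percentage points) (oak / cedar / alder / ash / none)
- amount of target at the outlet or at the end, in percent of the substrate put in, oak
- amount of target at the outlet or at the end, in percent of the substrate put in, cedar
- amount of target at the outlet or at the end, in percent of the substrate put in, alder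
- amount of target at the outlet or at the end, in percent of the substrate put in, ash

Two times carry the reckoning here. One is the run, 3.0 d, which is also the residence time of oak. The other is the reaction time, the time in which equimolar [substrate] and [reagent] halve under a rate proportional to their product. The last spring reading gives it as 2.37 d. The first reading gives 2.00 d, which is shorter, so the spring rate falls behind that product law, and the longer value carries this drift as an average. The ratio of the run to the reaction time of 2.37 d (a Damköhler number) is 1.27. At its last reading spring still held 44.1 % of its substrate, and target was 91.2 % of the substrate converted.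

Cedar has the charge and the time of spring, so the reckoning takes the last spring reading, 51.0 %. For oak the same law sets conversion divided by the square of the unconverted fraction equal to the ratio, which reckons target at 38.6 %. A dose over 1.50 d arrives on average 0.750 d late, so alder and ash are both reckoned with a ratio of 0.951, which gives target 44.5 %. This reckoning therefore puts cedar ahead by 6.5 percentage points.

The forecast, with “Cedar simply repeats spring”, names cedar and gives 38 %, 51 %, 41 % and 44 % for oak, cedar, alder and ash.

The flasks give 36.1 %, 50.5 %, 45.3 % and 43.5 % in that order, so cedar leads.

    reagent + first chain carrier ⇌ target + second chain carrier (K = 0.390, k = 7000 M⁻¹ min⁻¹)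
    substrate + second chain carrier → released group + first chain carrier (k = 7000 M⁻¹ min⁻¹)
    2 first chain carrier → ended chains B (k = 2.00 × 10⁶ M⁻¹ s⁻¹)
    initiator → 2 initiating radical (k = 1.40 × 10⁻⁴ min⁻¹)
    substrate + initiating radical → capped initiator + first chain carrier (k = 2.50 × 10⁵ M⁻¹ min⁻¹)
    2 second chain carrier → ended chains A (k = 1.00 × 10⁶ M⁻¹ s⁻¹)

Oak lies 2.5 points under the reckoned 38.6 %, while alder stands above and ash below the reckoned 44.5 %. The reaction time read off spring, 2.37 d, is shorter than the 3.4 d half-life of initiator by its decomposition step alone, a ratio of 1.45. With chains ending in pairs, the summer mixture's reaction time, scaled by the square root of the initiator ratio, is 1.93 d. Over 3.0 d that reckons target at 55.5 %, and that mixture gives 54.3 %.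

The numbers in the tables were generated by integration for an exercise; scatter was added.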